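All runs are simulated for substances that don't exist; noise was put on by code.

| flask | substrate | coupling partner | remark | time |
|---|---|---|---|---|
| teal | 42 mM | 1.1 equiv | run made earlier |  |
| green | 42 mM | 1.8 equiv | run made earlier |  |
| flask | 42 mM | 0.800 equiv |  | 8.0 d |

| run | time / d | substrate / % | target / % | intermediate A / % |
|---|---|---|---|---|
| teal | 0.625 | 12.2 | 36.1 | 48.5 |
| teal | 1.25 | 6.0 | 38.4 | 52.4 |
| teal | 2.50 | 5.5 | 39.2 | 53.9 |
| teal | 4.00 | 6.1 | 38.6 | 53.0 |
| teal | 8.00 | 3.7 | 40.0 | 55.0 |
| green | 0.625 | 10.3 | 48.6 | 36.1 |
| green | 1.25 | 4.3 | 51.8 | 40.9 |
| green | 2.50 | 2.1 | 53.1 | 42.7 |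
| green | 4.00 | 4.1 | 51.6 | 41.7 |
| green | 8.00 | 5.0 | 53.2 | 41.7 |

(standard deviation of a reading: 1 percentage point)

- the earlier runs were read with a standard deviation of 1 percentage point
- what has gone from substrate into another species counts as reacted, even if it can come back

1. part of the substrate gone at 8.0 d
2. the target standing at 8.0 d, as a percentage of the substrate charged
3. the intermediate A standing at 8.0 d, as a percentage of the substrate charged
4. the intermediate B standing at 8.0 d, as a percentage of the substrate charged
5. amount of target if the flask were left three thousand times as long, in percent of the substrate charged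

The teal run stands level from 2.50 d to 8.00 d, and the green run does too, so we read both plateaus as equilibrium (thermodynamic control) and compare two amounts: the free coupling partner P, which is the charge less the target formed, and a crossing concentration P*. At 8.00 d the teal run has P = 29.4 mM and more intermediate A than target, while the green run has P = 53.3 mM and more target than intermediate A. Target over intermediate A, divided by P, reads 24.7 /M in teal and 24.0 /M in green, which agree within the scatter. The inverse of their mean is P*, the free partner at which target equals intermediate A, 41.1 mM, so on these plateaus target over intermediate A reads P/P*.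

Our flask charges 33.6 mM of partner, less than P*, so we expect intermediate A to stay ahead of target. In the teal run at 8.00 d, intermediate A read 91.7% of everything that was not target. Taking that share and P* over to a plateau in our flask, our reckoning gives 31.3% target and 63.0% intermediate A.

The forecast, slightly different, gave 94.3% conversion, 30.8% target, 62.3% intermediate A, 1.2% intermediate B and 31% target at long time, adding “No drift is visible”.

The flask gives 94.4%, 30.6%, 61.5%, 2.24% and 30.6%, in that order.

    substrate ⇌ intermediate A (K = 11.0, k = 0.00350 /min)
    substrate ⇌ intermediate B (K = 0.400, k = 0.00190 /min)
    coupling partner + intermediate A ⇌ target (K = 24.0 /M, k = 0.200 /M/min)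

At 8.00 d the flask has free partner 20.7 mM against P* of 41.1 mM, a ratio of 0.504, and target over intermediate A stands at 0.498. The neighbour at 170 mM substrate, with the same equivalents, has free partner 49.1 mM, more than P*, a ratio of 1.19, and its target over intermediate A stands at 1.18.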